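All runs were computed for substances that don't exist; scatter was added.

The south-east run, with twice the transfer agent of the west run and a protic impurity of 0.025 M, between the 0.017 M of west and the 0.038 M of south-west, reads 32% monomer in chains at 6.00 d, against 52% in west and 50% in south-west. So you read transfer as ending growth rather than restarting it, and reckon one chain per pre-initiator.

| setting | west | south-west | south-east | flask |
|---|---|---|---|---|
| free monomer | 0.50 M | 0.50 M | 0.50 M | 0.50 M |
| transfer agent | 5 mM | 5 mM | 10 mM | 5.00 mM |
| protic impurity | 0.017 M | 0.038 M | 0.025 M | 0.0250 M |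
| pre-initiator | 1.2 mM | 1.2 mM | 1.2 mM | 1.2 mM |
| remark | run made earlier | run made earlier | run made earlier |  |
| time |  |  |  | 10 d |

| run | time / d | monomer in chains / % | free monomer / % |
|---|---|---|---|
| west | 0.833 | 7 | 94 |
| west | 1.67 | 18 | 79 |
| west | 2.50 | 27 | 69 |
| west | 3.00 | 31 | 63 |
| west | 4.00 | 41 | 55 |
| west | 5.00 | 47 | 50 |
| west | 6.00 | 52 | 45 |
| south-west | 0.833 | 4 | 88 |
| south-west | 1.67 | 13 | 75 |
| south-west | 2.50 | 25 | 67 |
| south-west | 3.00 | 32 | 63 |
| south-west | 4.00 | 40 | 52 |
| south-west | 5.00 | 48 | 46 |
| south-west | 6.00 | 50 | 42 |
| south-east | 0.500 | 1 | 92 |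
| south-east | 1.67 | 12 | 87 |
| south-east | 3.00 | 21 | 76 |
| south-east | 4.00 | 24 | 68 |
| south-east | 6.00 | 32 | 61 |

(standard deviation of a reading: 1.5 percentage points)

1. average number of monomer units in a chain (chains begun, living or dead) at 10 d
2. part of the free monomer that has reacted at 10 d

- the average divides the monomer in chains by the number of chains begun, living and dead together
- the numbers in the tables scatter with a standard deviation of 1.5 percentage points
- the earlier runs do not show the number of chains; that part of a forecast is a guess

Build the flask up. With growth as the sole step and the charge of free monomer ending in chains, dp is 417. Add the quench: the south-west readings at 6.00 d fall short by 8.00%, against [protic impurity]/[free monomer] of 7.60%, so take one monomer per impurity, and dp drops to 396.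

Now add the fading of growth. Averaging west and south-west, which bracket this flask's impurity, the pseudo-first-order loss of free monomer reads 0.160 d⁻¹, then 0.103 d⁻¹. Holding the later rate to 10 d leaves 28.8% free. That rate is falling, though, so go round again: the same fading gives 0.0491 d⁻¹ for the last stretch and leaves 35.7%. Your chain yield, the part of the unquenched monomer standing in chains at the asked time, is 62.4%, and yield times unquenched monomer per pre-initiator gives dp 247.

The forecast differs: dp 85 and c 68%, counting “1.2 mM of starts plus transfer events”. Your own c is 64.3%.

The flask gives dp 291 and c 66.7%.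

    free monomer + living end → monomer in chains + living end, rate k1*[living end]*[free monomer] (k = 1.30 M⁻¹ min⁻¹)
    free monomer + initiator → living end + monomer in chains (k = 0.00380 M⁻¹ min⁻¹)
    pre-initiator → initiator (k = 1.70 × 10⁻⁴ min⁻¹)
    protic impurity + free monomer → quenched substrate (k = 0.00630 M⁻¹ min⁻¹)
    living end + transfer agent → dead chain (kL = 0.290 M⁻¹ min⁻¹)

In the flask, protic impurity went early: half its turnover was done by 0.155 d, and at 5.00 d it stands at 0% with quenched substrate at 5.00%. Growth ran while pre-initiator fed initiator: half the turnover of free monomer into chains up to 10 d was done by 2.79 d, and at 10 d pre-initiator stands at 8.65% of its charge. The dp of 247 from your yield lies below the flask's 291, and the flask's chains begun at 10.0 d stand at 1.06 mM, less than the 1.2 mM of pre-initiator charged. For the neighbour charged with 0.85 M of free monomer, the same yield gives 429; the computed dp is 502.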